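**Plan**
1. Retrosynthesis: the two acids are released last (butenolide opening at C15, fluoride cleavage of a 2-(trimethylsilyl)ethyl ester at C19). C13–C16 come off at C12–C13 (alkynylation of a C12 aldehyde), C17 at C8=C17 (Wittig on a C8 ketone), and C1–C2 is taken back to an alkene. Then C3–C4 and C5–C10 are cut together by a retro-[4+2].
2. Enabling feature: in ring A the C4–C5 edge carries the C19 carboxyl on C4, so C4=C5 can be an α-methyl enoate dienophile, and the four carbons opposite (C10–C1–C2–C3) a diene. C5 and C10 are also joined by the C6–C7–C8–C9 bridge of ring B, so the open-chain precursor is a 1,7,9-decatriene whose cycloaddition closes rings B and A together.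
3. Forward: aldehyde 6 (C4–C8, C18, C19) and propargylic mesylate 13 (C9–C12, C10≡C1) are joined at C8–C9. Methyl C20 and vinyl C2–C3 are put on the alkyne, C8 is oxidised, and the triene cyclises. C1=C2 is then hydrogenated, C8=O methylenated and the side chain built.
4. Stereochemistry: C9 comes from the (S)-mesylate (asymmetric transfer hydrogenation, then anti-SN2′/syn-SE2′ transfer). C10, C5 and C4 are set in the cycloaddition by the (E)-diene, the (Z)-enoate and the equatorial C11 arm on C9. C12 comes from catalyst-controlled alkynylation and 13Z from syn-carbocupration.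
5. Helpers removed later: the C8 ketone (keeps C17 out of the hydrogenation), the C1=C2 bond, the silylethyl ester on the hindered C19 acid, and the butenolide that carries the (Z)-hydroxy acid.

Key step: step 14

Remark: positions use labdane numbering (ring A = C1–C5 and C10; ring B = C5–C10; C11, C12 the first side-chain carbons on C9; C17 on C8; C18 methyl and C19 carboxyl on C4; C20 methyl on C10); β is the face of C20.
Remark (assumption): the (R,R)-ProPhenol zinc catalyst is taken to add the alkynyl group to the face of aldehyde 25 that gives the 12S carbinol; if Mosher analysis of 27 shows the opposite sense, the (S,S)-ligand is used with no other change.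
Remark (assumption): the target is taken to be isolable as the free hydroxy diacid when kept cold near pH 4; stronger acid would close it back to the butenolide.

**Step 1**
Reactants: 1 pent-4-enal; 2 ethyl 2-[bis(2,2,2-trifluoroethoxy)phosphoryl]propanoate
Product: 3 ethyl (2Z)-2-methylhepta-2,6-dienoate
Conditions: KN(SiMe3)2, 18-crown-6, THF, −78 °C
Reagents that add atoms: none
Why: Still–Gennari olefination, in which the electron-poor phosphonate makes elimination of the first-formed adduct fast and should give the (Z)-trisubstituted enoate that later places the carboxyl cis to C6.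

**Step 2**
Reactants: 3 ethyl (2Z)-2-methylhepta-2,6-dienoate
Product: 4 (2Z)-2-methylhepta-2,6-dienoic acid
Conditions: LiOH·H2O, THF/MeOH/H2O, 0 °C to rt; then aq. HCl to pH 3
Reagents that add atoms: lithium hydroxide, [Li+].[OH-]
Why: Saponification of an unhindered ester, run cold so that the (Z)-alkene should not isomerise.

**Step 3**
Reactants: 4 (2Z)-2-methylhepta-2,6-dienoic acid
Product: 5 2-(trimethylsilyl)ethyl (2Z)-2-methylhepta-2,6-dienoate
Conditions: 2-(trimethylsilyl)ethyl 2,2,2-trichloroacetimidate (2 equiv), toluene, 100 °C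
Reagents that add atoms: 2-(trimethylsilyl)ethyl 2,2,2-trichloroacetimidate, C[Si](C)(C)CCOC(=N)C(Cl)(Cl)Cl
Why: Promoter-free trichloroacetimidate esterification alkylates the carboxyl oxygen without acyl activation, so the (Z)-geometry should be kept while a fluoride-labile ester is installed for the later hindered C19 carboxyl.

**Step 4**
Reactants: 5 2-(trimethylsilyl)ethyl (2Z)-2-methylhepta-2,6-dienoate
Product: 6 2-(trimethylsilyl)ethyl (2Z)-2-methyl-6-oxohex-2-enoate
Conditions: OsO4 (2 mol %), NaIO4, 2,6-lutidine, dioxane/H2O, rt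
Reagents that add atoms: osmium tetroxide, O=[Os](=O)(=O)=O; sodium periodate, [Na+].[O-]I(=O)(=O)=O
Why: Lemieux–Johnson cleavage, in which the monosubstituted alkene should be dihydroxylated far faster than the trisubstituted, conjugated enoate.

**Step 5**
Reactants: 7 3-[(tert-butyldimethylsilyl)oxy]propanal; 8 ethynyltrimethylsilane
Product: 9 rac-5-[(tert-butyldimethylsilyl)oxy]-1-(trimethylsilyl)pent-1-yn-3-ol
Conditions: 8, n-BuLi, THF, −78 °C; then 7; aq. NH4Cl
Reagents that add atoms: none
Why: 1,2-Addition of a lithium acetylide to an aldehyde; the racemic carbinol is acceptable because it is oxidised in the next step.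

**Step 6**
Reactants: 9 rac-5-[(tert-butyldimethylsilyl)oxy]-1-(trimethylsilyl)pent-1-yn-3-ol
Product: 10 5-[(tert-butyldimethylsilyl)oxy]-1-(trimethylsilyl)pent-1-yn-3-one
Conditions: Dess–Martin periodinane, NaHCO3, CH2Cl2, 0 °C to rt
Reagents that add atoms: none
Why: Dess–Martin oxidation under buffered, non-basic conditions should give the ynone without β-elimination of the silyloxy group.

**Step 7**
Reactants: 10 5-[(tert-butyldimethylsilyl)oxy]-1-(trimethylsilyl)pent-1-yn-3-one
Product: 11 (3S)-5-[(tert-butyldimethylsilyl)oxy]-1-(trimethylsilyl)pent-1-yn-3-ol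
Conditions: Ru[(S,S)-TsNCH(Ph)CH(Ph)NH](p-cymene) (1 mol %), 2-propanol, rt
Reagents that add atoms: none
Why: Noyori asymmetric transfer hydrogenation, in which the alkynyl group takes the place of the aryl group of an aryl ketone so that the (S,S)-catalyst should deliver the (S)-carbinol, and the base-free amido complex spares the β-silyloxy ketone.

**Step 8**
Reactants: 11 (3S)-5-[(tert-butyldimethylsilyl)oxy]-1-(trimethylsilyl)pent-1-yn-3-ol
Product: 12 (3S)-5-[(tert-butyldimethylsilyl)oxy]pent-1-yn-3-ol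
Conditions: K2CO3 (0.2 equiv), MeOH, 0 °C
Reagents that add atoms: none
Why: Base-catalysed protodesilylation of the alkynylsilane should be much faster than loss of the primary silyl ether.

**Step 9**
Reactants: 12 (3S)-5-[(tert-butyldimethylsilyl)oxy]pent-1-yn-3-ol
Product: 13 (3S)-5-[(tert-butyldimethylsilyl)oxy]pent-1-yn-3-yl methanesulfonate
Conditions: MsCl, Et3N, CH2Cl2, −78 to 0 °C; used crude
Reagents that add atoms: methanesulfonyl chloride, CS(=O)(=O)Cl
Why: Sulfonylation at oxygen does not touch the stereocentre.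

**Step 10**
Reactants: 6 2-(trimethylsilyl)ethyl (2Z)-2-methyl-6-oxohex-2-enoate; 13 (3S)-propargylic mesylate
Product: 15 2-(trimethylsilyl)ethyl (2Z,6S,7R)-7-{2-[(tert-butyldimethylsilyl)oxy]ethyl}-6-hydroxy-2-methylnon-2-en-8-ynoate, via allenyl(ethyl)zinc 14 (not isolated)
Conditions: Pd(OAc)2 (5 mol %), PPh3 (5 mol %), Et2Zn (3 equiv), THF, −78 to −20 °C; aq. NH4Cl
Reagents that add atoms: none
Why: Marshall propargylation, in which zerovalent palladium displaces the mesylate anti (SN2′), transfer to zinc keeps the allene axis and the closed SE2′ addition to the aldehyde forms C8–C9 anti to the departed oxygen, so that (S)-13 should give the (R)-configured C9 as the anti adduct (the C8 carbinol is oxidised later).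

**Step 11**
Reactants: 15 homopropargylic alcohol
Product: 17 2-(trimethylsilyl)ethyl (2Z,6S,7R,8E)-7-{2-[(tert-butyldimethylsilyl)oxy]ethyl}-6-hydroxy-9-iodo-2,8-dimethylnona-2,8-dienoate, via alkenyldimethylalane 16 (not isolated)
Conditions: Me3Al (4 equiv), Cp2ZrCl2 (0.3 equiv), H2O (1 equiv), CH2Cl2, −20 °C; then I2, THF, −20 to 0 °C; aq. potassium sodium tartrate
Reagents that add atoms: trimethylaluminium, C[Al](C)C; iodine, [I][I]
Why: Negishi zirconium-catalysed carboalumination adds methyl and aluminium syn with methyl on the internal carbon, and iodinolysis with retention should give the (E)-iodide with C9 trans to iodine, the cold water-accelerated protocol being chosen to spare the ester.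

**Step 12**
Reactants: 17 (E)-alkenyl iodide; 18 4,4,5,5-tetramethyl-2-vinyl-1,3,2-dioxaborolane
Product: 19 2-(trimethylsilyl)ethyl (2Z,6S,7R,8E)-7-{2-[(tert-butyldimethylsilyl)oxy]ethyl}-6-hydroxy-2,8-dimethylundeca-2,8,10-trienoate
Conditions: PdCl2(dppf) (5 mol %), K3PO4 (aq.), THF, 45 °C
Reagents that add atoms: none
Why: Suzuki–Miyaura coupling proceeds with retention at the alkenyl iodide and should give the (E)-diene with the tether outside and the C20 methyl inside.

**Step 13**
Reactants: 19 dienyl alcohol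
Product: 20 2-(trimethylsilyl)ethyl (2Z,7R,8E)-7-{2-[(tert-butyldimethylsilyl)oxy]ethyl}-2,8-dimethyl-6-oxoundeca-2,8,10-trienoate
Conditions: Dess–Martin periodinane, NaHCO3, CH2Cl2, 0 °C; filtered through neutral alumina and used at once
Reagents that add atoms: none
Why: Dess–Martin oxidation is neutral enough that the β,γ-unsaturated ketone should form without migration of the diene into conjugation or epimerisation at C9.

**Step 14**
Reactants: 20 keto trienoate
Product: 21 2-(trimethylsilyl)ethyl (1S,4aS,5R,8aR)-5-{2-[(tert-butyldimethylsilyl)oxy]ethyl}-1,4a-dimethyl-6-oxo-1,2,4a,5,6,7,8,8a-octahydronaphthalene-1-carboxylate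
Conditions: toluene (0.005 M), BHT (10 mol %), 180 °C, sealed silylated glass tube
Reagents that add atoms: none
Why: Mechanism and type: a thermal, concerted but asynchronous [4+2] cycloaddition (type 1 intramolecular Diels–Alder reaction of a 1,7,9-decatriene) in which the diene C10=C1–C2=C3 adds suprafacially to the enoate C4=C5, the closest known reaction type being the thermal cyclisation of 2,8,10-undecatrienoates to trans-octalins. Ring closure: ring B closes as a six-membered ring across the four-atom tether C6–C7–C8–C9 in a chair-like arrangement (bond C5–C10), and ring A is the cyclohexene made by the cycloaddition itself (bonds C5–C10 and C3–C4). Stereocentres: C10 and C5 follow from the (E)-diene, which holds the tether outside and the C20 methyl inside, combined with C6 exo on the dienophile, so that H5 and C20 end trans; C4 follows from the (Z)-enoate, whose ester stays cis to C6 and therefore ends β, syn to C20; the absolute sense follows from C9, whose CH2CH2OTBS arm sits equatorial in the chair-like tether so that C5–C10 bonding occurs with H9 anti to C20. Selectivity needed: trans over cis fusion (ester-exo over ester-endo transition state) and one diene face; the first should be favoured because the exo site on C4 faces the inside C20 methyl, where the flat ester costs less than the C18 methyl would in the cis-fused alternative, and because no Lewis acid is used (it would favour ester-endo), the second by the equatorial preference at C9. The C8 ketone and the new C1=C2 bond are helpers removed in steps 15 and 16, and any minor diastereomer is separated here, before base is used.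

**Step 15**
Reactants: 21 octalone cycloadduct
Product: 22 2-(trimethylsilyl)ethyl (1S,4aS,5R,8aR)-5-{2-[(tert-butyldimethylsilyl)oxy]ethyl}-1,4a-dimethyl-6-oxodecahydronaphthalene-1-carboxylate
Conditions: H2 (1 atm), 10% Pd/C, EtOAc, rt
Reagents that add atoms: none
Why: Catalytic hydrogenation of the cis-disubstituted ring alkene removes the helper unsaturation and creates no stereocentre.

**Step 16**
Reactants: 22 decalone
Product: 23 2-(trimethylsilyl)ethyl (1S,4aR,5S,8aR)-5-{2-[(tert-butyldimethylsilyl)oxy]ethyl}-1,4a-dimethyl-6-methylidenedecahydronaphthalene-1-carboxylate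
Conditions: Ph3PCH3Br, KOtBu, toluene, rt to 80 °C
Reagents that add atoms: methylenetriphenylphosphorane, C=P(c1ccccc1)(c1ccccc1)c1ccccc1
Why: Wittig methylenation of the C8 ketone, where C9 already holds its side chain in the more stable equatorial position so that enolisation by the ylide cannot erode it, and the neopentyl-type ester is inert.

**Step 17**
Reactants: 23 silyl ether
Product: 24 2-(trimethylsilyl)ethyl (1S,4aR,5S,8aR)-5-(2-hydroxyethyl)-1,4a-dimethyl-6-methylidenedecahydronaphthalene-1-carboxylate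
Conditions: camphorsulfonic acid (10 mol %), MeOH/CH2Cl2, 0 °C
Reagents that add atoms: none
Why: Acid-catalysed methanolysis removes the primary silyl ether, and the silylethyl ester and the exocyclic alkene should tolerate these mild conditions.

**Step 18**
Reactants: 24 primary alcohol
Product: 25 2-(trimethylsilyl)ethyl (1S,4aR,5S,8aR)-1,4a-dimethyl-6-methylidene-5-(2-oxoethyl)decahydronaphthalene-1-carboxylate
Conditions: Dess–Martin periodinane, NaHCO3, CH2Cl2, 0 °C to rt
Reagents that add atoms: none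
Why: Dess–Martin oxidation gives the aldehyde under neutral conditions, which should avoid carbonyl-ene closure onto the C8 methylene.

**Step 19**
Reactants: 25 C12 aldehyde; 26 methyl prop-2-ynoate
Product: 27 2-(trimethylsilyl)ethyl (1S,4aR,5S,8aR)-5-[(2S)-2-hydroxy-5-methoxy-5-oxopent-3-yn-1-yl]-1,4a-dimethyl-6-methylidenedecahydronaphthalene-1-carboxylate
Conditions: (R,R)-ProPhenol (20 mol %), Me2Zn (3 equiv), Ph3PO (40 mol %), toluene, 4 °C; aq. NH4Cl
Reagents that add atoms: none
Why: Zinc–ProPhenol asymmetric alkynylation, in which the dinuclear zinc catalyst binds aldehyde and alkynylzinc together and should set the 12S carbinol by catalyst control (see the remark on ligand sense).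

**Step 20**
Reactants: 27 hydroxy ynoate
Product: 29 2-(trimethylsilyl)ethyl (1S,4aR,5S,8aR)-1,4a-dimethyl-6-methylidene-5-{[(2S)-3-methyl-5-oxo-2,5-dihydrofuran-2-yl]methyl}decahydronaphthalene-1-carboxylate, via open hydroxy enoate 28 (not isolated)
Conditions: Me2CuLi (3 equiv, from MeLi and CuI), THF, −78 °C; MeOH then aq. NH4Cl at −78 °C; warm to rt
Reagents that add atoms: lithium dimethylcuprate, [Li+].C[Cu-]C
Why: syn-Carbocupration of the ynoate puts the methyl on C13 and, after protonation with retention, leaves the ester cis to the C12 oxygen (13Z), so the hydroxy ester should close to the butenolide without touching C12.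

**Step 21**
Reactants: 29 butenolide ester
Product: 31 (1S,4aR,5S,8aR)-5-[(2S,3Z)-4-carboxy-2-hydroxy-3-methylbut-3-en-1-yl]-1,4a-dimethyl-6-methylidenedecahydronaphthalene-1-carboxylic acid, via ring-opened silylethyl ester 30 (not isolated)
Conditions: LiOH (4 equiv), THF/H2O, 0 °C; evaporate; Bu4NF (5 equiv), THF, 40 °C; 0.5 M HCl at 0 °C to pH 4, immediate extraction
Reagents that add atoms: lithium hydroxide, [Li+].[OH-]
Why: Hydroxide opens the butenolide at the acyl carbon (C12 and the 13Z alkene untouched), fluoride then attacks silicon and fragments the silylethyl group to free the shielded C19 carboxylate, and brief cold acidification should give the diacid before it can lactonise.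

**Compound list**
1 | pent-4-enal | C=CCCC=O | starting material
2 | ethyl 2-[bis(2,2,2-trifluoroethoxy)phosphoryl]propanoate | CCOC(=O)C(C)P(=O)(OCC(F)(F)F)OCC(F)(F)F | starting material
3 | ethyl (2Z)-2-methylhepta-2,6-dienoate | C=CCC/C=C(/C)C(=O)OCC | intermediate
4 | (2Z)-2-methylhepta-2,6-dienoic acid | C=CCC/C=C(/C)C(=O)O | intermediate
5 | 2-(trimethylsilyl)ethyl (2Z)-2-methylhepta-2,6-dienoate | C=CCC/C=C(/C)C(=O)OCC[Si](C)(C)C | intermediate
6 | 2-(trimethylsilyl)ethyl (2Z)-2-methyl-6-oxohex-2-enoate | O=CCC/C=C(/C)C(=O)OCC[Si](C)(C)C | intermediate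
7 | 3-[(tert-butyldimethylsilyl)oxy]propanal | O=CCCO[Si](C)(C)C(C)(C)C | starting material
8 | ethynyltrimethylsilane | C#C[Si](C)(C)C | starting material
9 | rac-5-[(tert-butyldimethylsilyl)oxy]-1-(trimethylsilyl)pent-1-yn-3-ol | C[Si](C)(C)C#CC(O)CCO[Si](C)(C)C(C)(C)C | intermediate
10 | 5-[(tert-butyldimethylsilyl)oxy]-1-(trimethylsilyl)pent-1-yn-3-one | C[Si](C)(C)C#CC(=O)CCO[Si](C)(C)C(C)(C)C | intermediate
11 | (3S)-5-[(tert-butyldimethylsilyl)oxy]-1-(trimethylsilyl)pent-1-yn-3-ol | C[Si](C)(C)C#C[C@@H](O)CCO[Si](C)(C)C(C)(C)C | intermediate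
12 | (3S)-5-[(tert-butyldimethylsilyl)oxy]pent-1-yn-3-ol | C#C[C@@H](O)CCO[Si](C)(C)C(C)(C)C | intermediate
13 | (3S)-5-[(tert-butyldimethylsilyl)oxy]pent-1-yn-3-yl methanesulfonate | C#C[C@@H](OS(C)(=O)=O)CCO[Si](C)(C)C(C)(C)C | intermediate
14 | ethyl{5-[(tert-butyldimethylsilyl)oxy]penta-1,2-dien-1-yl}zinc, axially chiral allenylzinc formed by anti SN2′ displacement (expected M axis; the axis is not encoded in the SMILES) | CC[Zn]C=C=CCCO[Si](C)(C)C(C)(C)C | intermediate
15 | 2-(trimethylsilyl)ethyl (2Z,6S,7R)-7-{2-[(tert-butyldimethylsilyl)oxy]ethyl}-6-hydroxy-2-methylnon-2-en-8-ynoate | C#C[C@@H](CCO[Si](C)(C)C(C)(C)C)[C@@H](O)CC/C=C(/C)C(=O)OCC[Si](C)(C)C | intermediate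
16 | (E)-alkenyldimethylalane of 15 with the C8 oxygen as its dimethylaluminium alkoxide | C[Al](C)/C=C(\C)[C@@H](CCO[Si](C)(C)C(C)(C)C)[C@@H](O[Al](C)C)CC/C=C(/C)C(=O)OCC[Si](C)(C)C | intermediate
17 | 2-(trimethylsilyl)ethyl (2Z,6S,7R,8E)-7-{2-[(tert-butyldimethylsilyl)oxy]ethyl}-6-hydroxy-9-iodo-2,8-dimethylnona-2,8-dienoate | I/C=C(\C)[C@@H](CCO[Si](C)(C)C(C)(C)C)[C@@H](O)CC/C=C(/C)C(=O)OCC[Si](C)(C)C | intermediate
18 | 4,4,5,5-tetramethyl-2-vinyl-1,3,2-dioxaborolane | C=CB1OC(C)(C)C(C)(C)O1 | starting material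
19 | 2-(trimethylsilyl)ethyl (2Z,6S,7R,8E)-7-{2-[(tert-butyldimethylsilyl)oxy]ethyl}-6-hydroxy-2,8-dimethylundeca-2,8,10-trienoate | C=C/C=C(\C)[C@@H](CCO[Si](C)(C)C(C)(C)C)[C@@H](O)CC/C=C(/C)C(=O)OCC[Si](C)(C)C | intermediate
20 | 2-(trimethylsilyl)ethyl (2Z,7R,8E)-7-{2-[(tert-butyldimethylsilyl)oxy]ethyl}-2,8-dimethyl-6-oxoundeca-2,8,10-trienoate | C=C/C=C(\C)[C@@H](CCO[Si](C)(C)C(C)(C)C)C(=O)CC/C=C(/C)C(=O)OCC[Si](C)(C)C | intermediate
21 | 2-(trimethylsilyl)ethyl (1S,4aS,5R,8aR)-5-{2-[(tert-butyldimethylsilyl)oxy]ethyl}-1,4a-dimethyl-6-oxo-1,2,4a,5,6,7,8,8a-octahydronaphthalene-1-carboxylate (trans-fused; 5α-H, 9α-H, 10β-methyl, 4β-ester, C1=C2 alkene) | O=C1CC[C@@H]2[C@](C)(C=CC[C@]2(C)C(=O)OCC[Si](C)(C)C)[C@H]1CCO[Si](C)(C)C(C)(C)C | intermediate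
22 | 2-(trimethylsilyl)ethyl (1S,4aS,5R,8aR)-5-{2-[(tert-butyldimethylsilyl)oxy]ethyl}-1,4a-dimethyl-6-oxodecahydronaphthalene-1-carboxylate | O=C1CC[C@@H]2[C@](C)(CCC[C@]2(C)C(=O)OCC[Si](C)(C)C)[C@H]1CCO[Si](C)(C)C(C)(C)C | intermediate
23 | 2-(trimethylsilyl)ethyl (1S,4aR,5S,8aR)-5-{2-[(tert-butyldimethylsilyl)oxy]ethyl}-1,4a-dimethyl-6-methylidenedecahydronaphthalene-1-carboxylate | C=C1CC[C@@H]2[C@](C)(CCC[C@]2(C)C(=O)OCC[Si](C)(C)C)[C@H]1CCO[Si](C)(C)C(C)(C)C | intermediate
24 | 2-(trimethylsilyl)ethyl (1S,4aR,5S,8aR)-5-(2-hydroxyethyl)-1,4a-dimethyl-6-methylidenedecahydronaphthalene-1-carboxylate | C=C1CC[C@@H]2[C@](C)(CCC[C@]2(C)C(=O)OCC[Si](C)(C)C)[C@H]1CCO | intermediate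
25 | 2-(trimethylsilyl)ethyl (1S,4aR,5S,8aR)-1,4a-dimethyl-6-methylidene-5-(2-oxoethyl)decahydronaphthalene-1-carboxylate | C=C1CC[C@@H]2[C@](C)(CCC[C@]2(C)C(=O)OCC[Si](C)(C)C)[C@H]1CC=O | intermediate
26 | methyl prop-2-ynoate | C#CC(=O)OC | starting material
27 | 2-(trimethylsilyl)ethyl (1S,4aR,5S,8aR)-5-[(2S)-2-hydroxy-5-methoxy-5-oxopent-3-yn-1-yl]-1,4a-dimethyl-6-methylidenedecahydronaphthalene-1-carboxylate | C=C1CC[C@@H]2[C@](C)(CCC[C@]2(C)C(=O)OCC[Si](C)(C)C)[C@H]1C[C@H](O)C#CC(=O)OC | intermediate
28 | 2-(trimethylsilyl)ethyl (1S,4aR,5S,8aR)-5-[(2S,3Z)-2-hydroxy-5-methoxy-3-methyl-5-oxopent-3-en-1-yl]-1,4a-dimethyl-6-methylidenedecahydronaphthalene-1-carboxylate | C=C1CC[C@@H]2[C@](C)(CCC[C@]2(C)C(=O)OCC[Si](C)(C)C)[C@H]1C[C@H](O)/C(C)=C\C(=O)OC | intermediate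
29 | 2-(trimethylsilyl)ethyl (1S,4aR,5S,8aR)-1,4a-dimethyl-6-methylidene-5-{[(2S)-3-methyl-5-oxo-2,5-dihydrofuran-2-yl]methyl}decahydronaphthalene-1-carboxylate | C=C1CC[C@@H]2[C@](C)(CCC[C@]2(C)C(=O)OCC[Si](C)(C)C)[C@H]1C[C@@H]3OC(=O)C=C3C | intermediate
30 | 2-(trimethylsilyl)ethyl (1S,4aR,5S,8aR)-5-[(2S,3Z)-4-carboxy-2-hydroxy-3-methylbut-3-en-1-yl]-1,4a-dimethyl-6-methylidenedecahydronaphthalene-1-carboxylate (present in the flask as its lithium salt) | C=C1CC[C@@H]2[C@](C)(CCC[C@]2(C)C(=O)OCC[Si](C)(C)C)[C@H]1C[C@H](O)/C(C)=C\C(=O)O | intermediate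
31 | (1S,4aR,5S,8aR)-5-[(2S,3Z)-4-carboxy-2-hydroxy-3-methylbut-3-en-1-yl]-1,4a-dimethyl-6-methylidenedecahydronaphthalene-1-carboxylic acid | C=C1CC[C@@H]2[C@](C)(CCC[C@]2(C)C(=O)O)[C@H]1C[C@H](O)/C(C)=C\C(=O)O | target

**Totals**
Total step count: 21. Longest linear sequence: 17 steps (steps 5–21, from 7 and 8).

**Steps most likely to fail**

Step 14. The trisubstituted dienophile and the inside methyl of the diene slow the cycloaddition. A [1,5]-hydrogen shift from C20 to C3, or closure through the ester-endo transition state to the cis-fused isomer, may then compete. Fallback: the diene is made electron-rich and polarity-matched by a sulfur substituent at C3. From 17, Dess–Martin oxidation (NaHCO3, CH2Cl2, 0 °C) gives the iodo ketone F1. Base-free Stille coupling with (E)-tributyl[2-(phenylsulfanyl)ethenyl]stannane (Pd2(dba)3, AsPh3, NMP, rt) gives the phenylsulfanyl diene F2. Its cycloaddition (toluene, about 110 °C; the sulfur-bearing C3 bonds to the ester-bearing C4, C10 to the β-carbon C5) should give the sulfide cycloadduct F3. Deactivated Raney nickel in acetone/EtOH then removes sulfur and saturates C1=C2 in one operation, and the route is rejoined at 22.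

Step 11. The aluminium reagent may attack the enoate, or regiocontrol may be lost at the branched alkyne. Fallback: copper-catalysed borylmethylation in place of carboalumination. From 15, TESCl/imidazole (DMF, 0 °C) gives the triethylsilyl ether F4. CuCl (10 mol %), Xantphos, NaOtBu, B2pin2 and MeI in THF at rt (syn borylcupration, then methylation with retention) give the (E)-alkenylboronate F5. Suzuki coupling with vinyl bromide (PdCl2(dppf), K3PO4, THF/H2O) gives the silyl-protected triene F6. PPTS in MeOH at 0 °C removes the triethylsilyl group, and the route is rejoined at 19.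

Step 19. Alkynyl transfer to the enolisable, α-unbranched aldehyde may be slow, with aldol self-condensation competing, or catalyst control may be weak next to the bulky decalin. Fallback: the C12–C13 bond is made from the alkenyl side instead. From 25, Nozaki–Hiyama–Kishi coupling with methyl (2Z)-3-iodobut-2-enoate (CrCl2, NiCl2 cat., DMF, rt) and spontaneous lactonisation give 29 together with the C12-epimeric butenolide F7. The two are diastereomers and are separated by chromatography, and the route is rejoined at 29.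

**Further compounds**
F1 | step 14 | 2-(trimethylsilyl)ethyl (2Z,7R,8E)-7-{2-[(tert-butyldimethylsilyl)oxy]ethyl}-9-iodo-2,8-dimethyl-6-oxonona-2,8-dienoate | I/C=C(\C)[C@@H](CCO[Si](C)(C)C(C)(C)C)C(=O)CC/C=C(/C)C(=O)OCC[Si](C)(C)C
F2 | step 14 | 2-(trimethylsilyl)ethyl (2Z,7R,8E,10E)-7-{2-[(tert-butyldimethylsilyl)oxy]ethyl}-2,8-dimethyl-6-oxo-11-(phenylsulfanyl)undeca-2,8,10-trienoate | c1ccccc1S/C=C/C=C(\C)[C@@H](CCO[Si](C)(C)C(C)(C)C)C(=O)CC/C=C(/C)C(=O)OCC[Si](C)(C)C
F3 | step 14 | 3α-(phenylsulfanyl) analogue of 21 (sulfur on C3, on the face opposite to the C20 methyl) | O=C1CC[C@@H]2[C@](C)(C=C[C@@H](Sc3ccccc3)[C@]2(C)C(=O)OCC[Si](C)(C)C)[C@H]1CCO[Si](C)(C)C(C)(C)C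
F4 | step 11 | 2-(trimethylsilyl)ethyl (2Z,6S,7R)-7-{2-[(tert-butyldimethylsilyl)oxy]ethyl}-2-methyl-6-[(triethylsilyl)oxy]non-2-en-8-ynoate | C#C[C@@H](CCO[Si](C)(C)C(C)(C)C)[C@@H](O[Si](CC)(CC)CC)CC/C=C(/C)C(=O)OCC[Si](C)(C)C
F5 | step 11 | 2-(trimethylsilyl)ethyl (2Z,6S,7R,8E)-7-{2-[(tert-butyldimethylsilyl)oxy]ethyl}-2,8-dimethyl-9-(4,4,5,5-tetramethyl-1,3,2-dioxaborolan-2-yl)-6-[(triethylsilyl)oxy]nona-2,8-dienoate | CC1(C)OB(/C=C(\C)[C@@H](CCO[Si](C)(C)C(C)(C)C)[C@@H](O[Si](CC)(CC)CC)CC/C=C(/C)C(=O)OCC[Si](C)(C)C)OC1(C)C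
F6 | step 11 | 2-(trimethylsilyl)ethyl (2Z,6S,7R,8E)-7-{2-[(tert-butyldimethylsilyl)oxy]ethyl}-2,8-dimethyl-6-[(triethylsilyl)oxy]undeca-2,8,10-trienoate | C=C/C=C(\C)[C@@H](CCO[Si](C)(C)C(C)(C)C)[C@@H](O[Si](CC)(CC)CC)CC/C=C(/C)C(=O)OCC[Si](C)(C)C
F7 | step 19 | 2-(trimethylsilyl)ethyl (1S,4aR,5S,8aR)-1,4a-dimethyl-6-methylidene-5-{[(2R)-3-methyl-5-oxo-2,5-dihydrofuran-2-yl]methyl}decahydronaphthalene-1-carboxylate | C=C1CC[C@@H]2[C@](C)(CCC[C@]2(C)C(=O)OCC[Si](C)(C)C)[C@H]1C[C@H]3OC(=O)C=C3C
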